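## Retrosynthetic overview

- The target is the hydrolysis product of the C4 enol ether (2R)-4-ethoxy-2-pentadecyl-2H-chromene-5,8-diol, which is the aromatic tautomer of an isoaromatic cycloadduct.
- Key disconnection: an enantioselective oxa-[4+2] cycloaddition of hexadecanal (its C=O becomes C2–O1) onto 2-(1-ethoxyvinyl)-1,4-benzoquinone. It forms C2–C3 and O1–C8a in one operation, closes ring C onto ring A and sets C2.
- Enabling feature: ring A is a para-hydroquinone (oxygen on C5 and C8). At the quinone oxidation level C4a=C8a is a localized alkene β to C5=O, and with C4 as an enol ether the atoms C3=C4–C4a=C8a are a cisoid 2-oxy-1,3-diene. Aromatization of the adduct returns the hydroquinone without any redox reagent.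
- The diene comes from a Stille coupling of 2-bromo-1,4-benzoquinone with tributyl(1-ethoxyvinyl)stannane; the bromoquinone comes from bromohydroquinone.
- Ring order: ring A is bought as the benzenoid and carried as the quinone; ring C (the pyranone) is formed last, in the key step.

Key step: step 3

Assumption: the target is the (2R) enantiomer, and the (1S,2R)-aminoindanol-derived chromium catalyst is taken to direct attack to the Si face of hexadecanal, by analogy with the known sense of this catalyst class with simple alkoxydienes; if this new diene class shows the opposite sense, the (1R,2S) antipode is used.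

Assumption: hexadecanal is bought and freshly distilled so that it is free of acid.

## Route

Step 1
Reactants: 1 bromohydroquinone (2-bromobenzene-1,4-diol)
Product: 2 2-bromo-1,4-benzoquinone
Conditions: NaIO4 (1.2 equiv), wet SiO2, CH2Cl2, 23 °C, 30 min
Reagents that add atoms: none
Why: Two-electron oxidation of a hydroquinone to the para-quinone by periodate should be fast and clean and leaves the C–Br bond untouched.

Step 2
Reactants: 2 2-bromo-1,4-benzoquinone; 3 tributyl(1-ethoxyvinyl)stannane
Product: 4 2-(1-ethoxyvinyl)-1,4-benzoquinone
Conditions: Pd2(dba)3 (2.5 mol%), AsPh3 (20 mol%), THF, 23 °C, Ar, dark; cold filtration through neutral alumina (activity grade 3); kept as a cold dilute solution and used the same day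
Reagents that add atoms: none
Why: Stille cross-coupling, in which the bromoquinone C–Br bond is a highly activated vinylic bromide for oxidative addition to zerovalent palladium and the α-alkoxyvinylstannane transfers its vinyl group at room temperature under arsine acceleration, so the sensitive diene is never heated.

Step 3
Reactants: 4 2-(1-ethoxyvinyl)-1,4-benzoquinone; 5 hexadecanal
Product: 7 (2R)-4-ethoxy-2-pentadecyl-2H-chromene-5,8-diol, via isoaromatic cycloadduct 6 (not isolated)
Conditions: 5 (3 equiv), [Cr(L)Cl] (5 mol%; L = dianion of 2-(1-adamantyl)-6-{[(1S,2R)-2-hydroxyindan-1-yl]iminomethyl}-4-methylphenol), powdered 4 Å molecular sieves, t-BuOMe, 4 °C, 4 added over 12 h by syringe pump, then 23 °C, Ar, dark; then Et3N (10 mol%), 0 °C, 30 min; filtration through deactivated silica under Ar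
Reagents that add atoms: none
Why: Proposed new method: the chromium-bound aldehyde is attacked at carbon by the enol-ether terminus C3 of the cisoid diene C3=C4(OEt)–C4a=C8a while the carbonyl oxygen closes onto C8a, the β-carbon of the C5=O enone, in a polarity-matched, strongly asynchronous oxa-[4+2] cycloaddition (a Mukaiyama-type aldol followed by oxa-Michael closure in the stepwise limit) that gives the isoaromatic adduct 6; amine-mediated proton shifts (C8a–H to O8, C3–H to O5) then aromatize ring A to the hydroquinone 7, which makes the sequence irreversible and redox-neutral. The closest known reaction types are the enantioselective hetero-Diels–Alder reaction of unactivated aliphatic aldehydes with mono-oxygenated 1,3-dienes under this class of tridentate Schiff-base chromium chloride catalysts and the vinylquinone Diels–Alder reaction with tautomerization to the hydroquinone; a vinylquinone has not been shown as the 4π partner of an aldehyde C=O. Ring C is closed by the [4+2] cycloaddition (6-endo-trig at C8a if stepwise). C2 is set by catalyst control, the adamantyl-shielded trivalent chromium centre exposing the Si face of the bound aldehyde, whereas the C8a stereocentre of 6 is transient. The step needs periselectivity for the aldehyde over Diels–Alder dimerization through the unsubstituted C6=C7 bond of a second quinone, which is secured by the excess of aldehyde, the low stationary concentration of 4 and Lewis-acid activation of the aldehyde only. Regiochemistry needs no control because the ethoxy group makes C3 the only nucleophilic terminus and the quinone carbonyls make C8a the only electrophilic one.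

Step 4
Reactants: 7 (2R)-4-ethoxy-2-pentadecyl-2H-chromene-5,8-diol
Product: 8 (2R)-5,8-dihydroxy-2-pentadecylchroman-4-one
Conditions: 1 M HCl (aq)/THF 1:5, degassed, 0 °C to 23 °C, Ar, dark
Reagents that add atoms: water, O
Why: Acid-catalysed enol ether hydrolysis (C3 protonation, water addition to the C4 oxocarbenium ion, loss of ethanol) should give the ketone without touching C2, and brief exposure to dilute acid at low temperature should not open the chromanone ring.

## Compound list

1 | bromohydroquinone (2-bromobenzene-1,4-diol) | Oc1ccc(O)c(Br)c1 | starting material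
2 | 2-bromo-1,4-benzoquinone | O=C1C=CC(=O)C(Br)=C1 | intermediate
3 | tributyl(1-ethoxyvinyl)stannane | CCCC[Sn](CCCC)(CCCC)C(=C)OCC | starting material
4 | 2-(1-ethoxyvinyl)-1,4-benzoquinone | CCOC(=C)C1=CC(=O)C=CC1=O | intermediate
5 | hexadecanal | CCCCCCCCCCCCCCCC=O | starting material
6 | (2R)-4-ethoxy-2-pentadecyl-3,8a-dihydro-2H-chromene-5,8-dione (primary cycloadduct; C8a configuration not controlled and lost on aromatization) | CCCCCCCCCCCCCCC[C@@H]1CC(OCC)=C2C(=O)C=CC(=O)C2O1 | intermediate
7 | (2R)-4-ethoxy-2-pentadecyl-2H-chromene-5,8-diol | CCCCCCCCCCCCCCC[C@@H]1C=C(OCC)c2c(O)ccc(O)c2O1 | intermediate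
8 | (2R)-5,8-dihydroxy-2-pentadecylchroman-4-one | CCCCCCCCCCCCCCC[C@@H]1CC(=O)c2c(O)ccc(O)c2O1 | target

## Step count and risks

Total step count: 4. Longest linear sequence: 4 steps (1 → 2 → 4 → 7 → 8).

**Step 3 (key step).** Several processes can defeat it:
- Diels–Alder self-dimerization of the vinylquinone may outrun the catalysed addition to the aldehyde.
- The mild chromium Lewis acid may turn over too slowly with this electron-poor diene.
- Facial selectivity on the aldehyde may be poor.
- Hydrogen transfer from the product hydroquinone to unreacted quinone may consume the diene.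

Fallback (known chemistry, stepwise aldol at the arene oxidation level, then oxidative cyclization), setting out from 5 and returning at 8:
- 2',5'-Dimethoxyacetophenone is converted (TMSOTf, Et3N) into 1-(2,5-dimethoxyphenyl)-1-(trimethylsilyloxy)ethene F1.
- A Mukaiyama aldol addition of F1 to 5 at −78 °C in EtCN, catalysed by the B-butyl oxazaborolidinone from N-tosyltryptophan (enantiomer chosen for Si-face attack), should give (3R)-1-(2,5-dimethoxyphenyl)-3-(trimethylsilyloxy)octadecan-1-one F2.
- Dilute HCl work-up should give (3R)-1-(2,5-dimethoxyphenyl)-3-hydroxyoctadecan-1-one F3.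
- Oxidative demethylation with excess (NH4)2Ce(NO3)6 in MeCN/H2O should give 2-[(3R)-3-hydroxyoctadecanoyl]-1,4-benzoquinone F4.
- The hydroxyl of F4 should add in a 6-endo oxa-Michael sense to the quinone carbon next to the acyl group, and the resulting hydroquinone should be re-oxidized in the same flask to (2R)-2-pentadecylchromane-4,5,8-trione F5.
- Reduction of F5 with aqueous Na2S2O4 should give 8, with the aldol oxygen retained as O1 and C2 unchanged.

**Step 2.** The quinone may oxidize zerovalent palladium and stop turnover, the stannane may add to the quinone in a conjugate sense, or the product may dimerize or lose its enol ether on the adsorbent.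

Fallback (coupling at the protected hydroquinone level, with the quinone unveiled last under neutral conditions), setting out from 1 and returning at 4:
- Silylation of 1 (TBSCl, imidazole, DMF) should give 2-bromo-1,4-bis(tert-butyldimethylsilyloxy)benzene F6.
- Stille coupling of F6 with 3 (Pd(PPh3)4, toluene, 100 °C) should give 1,4-bis(tert-butyldimethylsilyloxy)-2-(1-ethoxyvinyl)benzene F7.
- Desilylation (Bu4NF, THF, 0 °C, pH 7 buffer work-up) should give 2-(1-ethoxyvinyl)benzene-1,4-diol F8.
- Oxidation of F8 with Ag2O and MgSO4 in Et2O at 0 °C, followed by filtration, should deliver 4 as a solution for immediate use.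

**Step 4.** The electron-rich hydroquinone enol ether may be oxidized by air before hydrolysis is complete, and configuration at C2 may erode through electrocyclic opening of the 2H-chromene or acid-induced opening and re-closure of the chromanone.

Fallback (hydrolysis on the protected hydroquinone, then neutral enzymatic deprotection), setting out from 7 and returning at 8:
- Acetylation of 7 (Ac2O, pyridine, DMAP) should give (2R)-4-ethoxy-2-pentadecyl-2H-chromene-5,8-diyl diacetate F9.
- Mild hydrolysis (pyridinium p-toluenesulfonate, wet acetone) should give (2R)-4-oxo-2-pentadecylchromane-5,8-diyl diacetate F10.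
- Deacetylation of F10 by a lipase (Candida antarctica lipase B, n-butanol, t-BuOMe, 30 °C) should give 8 without exposure to base.

Further compounds
F1 | step 3 | 1-(2,5-dimethoxyphenyl)-1-(trimethylsilyloxy)ethene | COc1ccc(OC)c(c1)C(=C)O[Si](C)(C)C
F2 | step 3 | (3R)-1-(2,5-dimethoxyphenyl)-3-(trimethylsilyloxy)octadecan-1-one | CCCCCCCCCCCCCCC[C@@H](O[Si](C)(C)C)CC(=O)c1cc(OC)ccc1OC
F3 | step 3 | (3R)-1-(2,5-dimethoxyphenyl)-3-hydroxyoctadecan-1-one | CCCCCCCCCCCCCCC[C@@H](O)CC(=O)c1cc(OC)ccc1OC
F4 | step 3 | 2-[(3R)-3-hydroxyoctadecanoyl]-1,4-benzoquinone | CCCCCCCCCCCCCCC[C@@H](O)CC(=O)C1=CC(=O)C=CC1=O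
F5 | step 3 | (2R)-2-pentadecylchromane-4,5,8-trione | CCCCCCCCCCCCCCC[C@@H]1CC(=O)C2=C(O1)C(=O)C=CC2=O
F6 | step 2 | 2-bromo-1,4-bis(tert-butyldimethylsilyloxy)benzene | CC(C)(C)[Si](C)(C)Oc1ccc(O[Si](C)(C)C(C)(C)C)c(Br)c1
F7 | step 2 | 1,4-bis(tert-butyldimethylsilyloxy)-2-(1-ethoxyvinyl)benzene | CCOC(=C)c1cc(O[Si](C)(C)C(C)(C)C)ccc1O[Si](C)(C)C(C)(C)C
F8 | step 2 | 2-(1-ethoxyvinyl)benzene-1,4-diol | CCOC(=C)c1cc(O)ccc1O
F9 | step 4 | (2R)-4-ethoxy-2-pentadecyl-2H-chromene-5,8-diyl diacetate | CCCCCCCCCCCCCCC[C@@H]1C=C(OCC)c2c(OC(C)=O)ccc(OC(C)=O)c2O1
F10 | step 4 | (2R)-4-oxo-2-pentadecylchromane-5,8-diyl diacetate | CCCCCCCCCCCCCCC[C@@H]1CC(=O)c2c(OC(C)=O)ccc(OC(C)=O)c2O1
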